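**Retrosynthetic overview**
1. Target ⇐ O‑acetylation of the hydroxy acid ⇐ fluoride cleavage of a silyl ether and a 2‑(trimethylsilyl)ethyl ester; C1=C10 ⇐ Pd/formate reduction of a C1 enol triflate.
2. C9 quaternary centre and enol triflate ⇐ copper‑catalysed 1,4‑addition of the C11–C16 Grignard fragment (from but‑3‑yn‑1‑ol by Zr‑catalysed carboalumination) to a bicyclic C9=C10–C1=O enone, enolate trapped as triflate.
3. Ring B (formed second) ⇐ intramolecular aldol condensation of a 1,7‑diketone (C10 enolate onto the C9 methyl ketone); C8 is set by equilibration.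
4. Diketone ⇐ Wittig C7=C8 olefination and hydrogenation of a ring A aldehyde ⇐ ketol cleavage of the five‑membered ring of a cis‑hydrindanedione (gives the C4 ester and the C7 aldehyde).
5. Ring A (formed first) ⇐ (S)‑proline‑catalysed intramolecular aldol (Hajos–Parrish) of the triketone from 2‑methylcyclopentane‑1,3‑dione and methyl vinyl ketone; cis‑hydrogenation sets C5.

Assumption: locants C1–C20 are halimane locants of the target (ring A = C1–C5 and C10; ring B = C5–C10; side chain C11–C16 on C9; C17 on C8; C20 on C9; acid carbon on C4); the target is (4S,5R,8S,9R,13E).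

**Ring A aldehyde**

Step 1
Reactants: 1 2‑methylcyclopentane‑1,3‑dione; 2 but‑3‑en‑2‑one (methyl vinyl ketone)
Product: 3 2‑methyl‑2‑(3‑oxobutyl)cyclopentane‑1,3‑dione
Conditions: H2O, AcOH (cat.), 70 °C
Reagents that add atoms: none
Why: Michael addition of the enolised 1,3‑dione to the enone; the product is achiral, its quaternary carbon (future C4) is prochiral.

Step 2
Reactants: 3 2‑methyl‑2‑(3‑oxobutyl)cyclopentane‑1,3‑dione
Product: 5 (7aS)‑7a‑methyl‑2,3,7,7a‑tetrahydro‑1H‑indene‑1,5(6H)‑dione [(S)‑Hajos–Parrish ketone], via Hajos ketol 4 (not isolated)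
Conditions: (S)‑proline (3 mol%), DMF, 20 °C; then H2SO4 (cat.), DMF, 95 °C; recrystallise
Reagents that add atoms: none
Why: Hajos–Parrish intramolecular aldol: the proline enamine of the side‑chain ketone attacks one of the two enantiotopic ring carbonyls through the acid‑directed transition state, fixing the quaternary centre as S (C4 of the target), and acid dehydrates the ketol to close ring A as the enone.

Step 3
Reactants: 5 (S)‑Hajos–Parrish ketone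
Product: 6 (3aR,7aS)‑7a‑methyloctahydro‑1H‑indene‑1,5‑dione (cis‑fused)
Conditions: H2 (1 atm), 5% Pd/C, EtOAc, 20 °C
Reagents that add atoms: none
Why: Heterogeneous hydrogenation of this enedione gives the cis‑fused hydrindanone, which places the new C5–H cis to the C4 methyl as in the target; the minor trans isomer is removed by chromatography.

Step 4
Reactants: 6 cis‑hydrindane‑1,5‑dione
Product: 7 (3a'R,7a'S)‑7a'‑methyloctahydrospiro[1,3‑dioxolane‑2,5'‑inden]‑1'‑one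
Conditions: ethylene glycol (1.1 equiv), PPTS (5 mol%), benzene, reflux (Dean–Stark)
Reagents that add atoms: ethylene glycol, OCCO
Why: Acid‑catalysed ketalisation is selective for the unhindered cyclohexanone carbonyl (future C1) over the neopentyl cyclopentanone carbonyl.

Step 5
Reactants: 7 monoketal
Product: 9 (3a'R,7a'S)‑2'‑hydroxy‑7a'‑methyloctahydrospiro[1,3‑dioxolane‑2,5'‑inden]‑1'‑one (both C2' epimers), via potassium enolate 8 (not isolated)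
Conditions: KN(SiMe3)2 (1.15 equiv), THF, −78 °C; then 3‑phenyl‑2‑(phenylsulfonyl)oxaziridine (1.3 equiv), −78 °C; AcOH quench
Reagents that add atoms: 3‑phenyl‑2‑(phenylsulfonyl)oxaziridine, O=S(=O)(c1ccccc1)N1OC1c1ccccc1
Why: Davis enolate hydroxylation; the ketone can only enolise toward C2' (the other α‑carbon is quaternary), and the new carbinol centre is destroyed in step 6.

Step 6
Reactants: 9 α‑hydroxy ketone
Product: 10 2‑(trimethylsilyl)ethyl (7R,8S)‑8‑methyl‑7‑(2‑oxoethyl)‑1,4‑dioxaspiro[4.5]decane‑8‑carboxylate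
Conditions: Pb(OAc)4 (1.2 equiv), Me3SiCH2CH2OH (10 equiv), benzene, 20 °C
Reagents that add atoms: 2‑(trimethylsilyl)ethanol, C[Si](C)(C)CCO
Why: Criegee‑type glycol cleavage of the α‑ketol through its hemiketal with the alcohol opens the five‑membered ring to the C4 ester and the C7 aldehyde without touching C4 or C5.

**Ylide**

Step 7
Reactants: 11 3‑bromobutan‑2‑one
Product: 12 (3‑oxobutan‑2‑yl)triphenylphosphonium bromide
Conditions: PPh3 (1.0 equiv), toluene, 80 °C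
Reagents that add atoms: triphenylphosphine, c1ccc(cc1)P(c1ccccc1)c1ccccc1
Why: SN2 quaternisation of the phosphine by the activated α‑bromo ketone.

Step 8
Reactants: 12 phosphonium bromide
Product: 13 3‑(triphenylphosphoranylidene)butan‑2‑one
Conditions: NaOH (1 M aq.), CH2Cl2, 20 °C
Reagents that add atoms: none
Why: Deprotonation of the acidic α‑acyl phosphonium salt gives the stabilised ylide.

**Ring B**

Step 9
Reactants: 10 ring A aldehyde; 13 acyl ylide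
Product: 14 2‑(trimethylsilyl)ethyl (7R,8S)‑8‑methyl‑7‑[(2E)‑3‑methyl‑4‑oxopent‑2‑en‑1‑yl]‑1,4‑dioxaspiro[4.5]decane‑8‑carboxylate
Conditions: toluene, 90 °C
Reagents that add atoms: none
Why: Wittig olefination with a stabilised ylide is aldehyde‑selective and gives the E enone, adding C8, C9, C17 and C20.

Step 10
Reactants: 14 E enone
Product: 15 2‑(trimethylsilyl)ethyl (7R,8S)‑8‑methyl‑7‑(3‑methyl‑4‑oxopentyl)‑1,4‑dioxaspiro[4.5]decane‑8‑carboxylate (1:1 at C8)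
Conditions: H2 (1 atm), 10% Pd/C, EtOAc, 20 °C
Reagents that add atoms: none
Why: Chemoselective hydrogenation of the conjugated C=C; C8 forms unselectively and is corrected in step 11.

Step 11
Reactants: 15 keto ketal
Product: 17 2‑(trimethylsilyl)ethyl (1S,6S,8aR)‑1,5,6‑trimethyl‑4‑oxo‑1,2,3,4,6,7,8,8a‑octahydronaphthalene‑1‑carboxylate, via diketone 16 (not isolated)
Conditions: PPTS (0.2 equiv), acetone–H2O 9:1, 55 °C; evaporate; then KOtBu (0.3 equiv), t‑BuOH–THF, 35 °C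
Reagents that add atoms: water, O
Why: Ketal hydrolysis then intramolecular aldol condensation: only the C10 enolate attacking the C9 ketone can dehydrate to a conjugated six‑ring enone (ring B); C8 equilibrates through the ketone enolate and the dienolate, and the epimer with the C8 methyl pseudoaxial, trans to H‑5 and free of A(1,2) strain with the C9 methyl, should dominate (estimated about 4:1, minor epimer recycled).

**Side chain**

Step 12
Reactants: 18 but‑3‑yn‑1‑ol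
Product: 19 1‑[(but‑3‑yn‑1‑yloxy)methyl]‑4‑methoxybenzene
Conditions: NaH (1.1 equiv), 4‑methoxybenzyl chloride (1.05 equiv), Bu4NI (cat.), THF, 0 → 20 °C
Reagents that add atoms: 4‑methoxybenzyl chloride, COc1ccc(CCl)cc1
Why: Williamson etherification of the alkoxide; the alkyne C–H is not deprotonated by NaH.

Step 13
Reactants: 19 PMB ether
Product: 21 ethyl (2E)‑5‑[(4‑methoxybenzyl)oxy]‑3‑methylpent‑2‑enoate, via alkenylalane 20 (not isolated)
Conditions: Me3Al (2.5 equiv), Cp2ZrCl2 (0.25 equiv), CH2Cl2, 0 → 20 °C; then ClCO2Et (3 equiv), 0 → 20 °C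
Reagents that add atoms: trimethylaluminium, C[Al](C)C; ethyl chloroformate, CCOC(=O)Cl
Why: Negishi carboalumination adds Me and Al syn across the alkyne with Al on the terminal carbon, and acylation of the C–Al bond with retention gives the E trisubstituted enoate (C13=C14).

Step 14
Reactants: 21 E enoate
Product: 22 (2E)‑5‑[(4‑methoxybenzyl)oxy]‑3‑methylpent‑2‑en‑1‑ol
Conditions: i‑Bu2AlH (2.3 equiv), CH2Cl2, −78 °C
Reagents that add atoms: none
Why: 1,2‑Reduction of the conjugated ester to the allylic alcohol; the alkene geometry is untouched.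

Step 15
Reactants: 22 allylic alcohol
Product: 23 tert‑butyl{[(2E)‑5‑[(4‑methoxybenzyl)oxy]‑3‑methylpent‑2‑en‑1‑yl]oxy}dimethylsilane
Conditions: t‑BuMe2SiCl (1.2 equiv), imidazole (2.5 equiv), DMF, 20 °C
Reagents that add atoms: tert‑butyldimethylsilyl chloride, CC(C)(C)[Si](C)(C)Cl
Why: Standard imidazole‑promoted silylation of the primary alcohol.

Step 16
Reactants: 23 silyl PMB diether
Product: 24 (3E)‑5‑{[tert‑butyl(dimethyl)silyl]oxy}‑3‑methylpent‑3‑en‑1‑ol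
Conditions: DDQ (1.2 equiv), CH2Cl2–pH 7 buffer 10:1, 0 °C
Reagents that add atoms: none
Why: Oxidative cleavage of the electron‑rich PMB ether; the silyl ether and alkene survive.

Step 17
Reactants: 24 homoallylic alcohol
Product: 25 {[(2E)‑5‑bromo‑3‑methylpent‑2‑en‑1‑yl]oxy}(tert‑butyl)dimethylsilane
Conditions: CBr4 (1.3 equiv), PPh3 (1.4 equiv), 2,6‑lutidine (0.2 equiv), CH2Cl2, 0 °C
Reagents that add atoms: tetrabromomethane, BrC(Br)(Br)Br
Why: Appel bromination of the primary alcohol under near‑neutral conditions.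

**Fragment union and endgame**

Step 18
Reactants: 17 bicyclic enone; 25 side‑chain bromide
Product: 28 2‑(trimethylsilyl)ethyl (1S,5R,6S,8aR)‑5‑[(3E)‑5‑{[tert‑butyl(dimethyl)silyl]oxy}‑3‑methylpent‑3‑en‑1‑yl]‑1,5,6‑trimethyl‑4‑{[(trifluoromethyl)sulfonyl]oxy}‑1,2,3,5,6,7,8,8a‑octahydronaphthalene‑1‑carboxylate, via Grignard reagent 26 (not isolated), via magnesium enolate 27 (not isolated)
Conditions: 25 (2.0 equiv), Mg, THF, 35 °C; then CuBr·SMe2 (0.3 equiv), 17, THF, −40 → −10 °C; then N‑(5‑chloropyridin‑2‑yl)bis(trifluoromethanesulfonyl)imide (2.5 equiv), −40 → 0 °C; H2O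
Reagents that add atoms: N‑(5‑chloropyridin‑2‑yl)bis(trifluoromethanesulfonyl)imide, FC(F)(F)S(=O)(=O)N(c1ccc(Cl)cn1)S(=O)(=O)C(F)(F)F
Why: Copper‑catalysed conjugate addition to the pulegone‑type enone creates C9: the Grignard enters axially on the α face, anti to the pseudoaxial C8 methyl, so the side chain is α and C20 β (9R), and O‑triflation of the regiodefined C1(O)=C10 enolate fixes the position of the future alkene.

Step 19
Reactants: 28 enol triflate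
Product: 29 2‑(trimethylsilyl)ethyl (1S,5R,6S,8aR)‑5‑[(3E)‑5‑{[tert‑butyl(dimethyl)silyl]oxy}‑3‑methylpent‑3‑en‑1‑yl]‑1,5,6‑trimethyl‑1,2,3,5,6,7,8,8a‑octahydronaphthalene‑1‑carboxylate
Conditions: Pd(OAc)2 (5 mol%), PPh3 (10 mol%), Bu3N (3 equiv), HCO2H (2 equiv), DMF, 60 °C
Reagents that add atoms: none
Why: Palladium‑catalysed formate reduction of the enol triflate (oxidative addition to zerovalent palladium, decarboxylation of formate, C–H reductive elimination) replaces OTf by H and leaves the double bond at C1=C10.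

Step 20
Reactants: 29 silyl ether silylethyl ester
Product: 30 (1S,5R,6S,8aR)‑5‑[(3E)‑5‑hydroxy‑3‑methylpent‑3‑en‑1‑yl]‑1,5,6‑trimethyl‑1,2,3,5,6,7,8,8a‑octahydronaphthalene‑1‑carboxylic acid
Conditions: Bu4NF (5 equiv), THF, 20 → 40 °C; then 0.5 M HCl to pH 3, 0 °C
Reagents that add atoms: none
Why: Fluoride cleaves the silyl ether and, by attack at silicon and β‑elimination, the hindered 2‑(trimethylsilyl)ethyl ester, so the neopentyl acid is freed without nucleophilic attack at its carbonyl.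

Step 21
Reactants: 30 hydroxy acid
Product: 31 (1S,5R,6S,8aR)‑5‑[(3E)‑5‑acetoxy‑3‑methylpent‑3‑en‑1‑yl]‑1,5,6‑trimethyl‑1,2,3,5,6,7,8,8a‑octahydronaphthalene‑1‑carboxylic acid (target)
Conditions: Ac2O (1.5 equiv), pyridine (3 equiv), DMAP (5 mol%), CH2Cl2, 0 °C; aq. NaHCO3, then pH 3 work‑up
Reagents that add atoms: acetic anhydride, CC(=O)OC(C)=O
Why: DMAP‑catalysed O‑acetylation of the primary allylic alcohol; the hindered tertiary acid is not esterified and any mixed anhydride is hydrolysed in the bicarbonate work‑up.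

**Compound list**
1 | 2‑methylcyclopentane‑1,3‑dione | CC1C(=O)CCC1=O | starting material
2 | but‑3‑en‑2‑one (methyl vinyl ketone) | CC(=O)C=C | starting material
3 | 2‑methyl‑2‑(3‑oxobutyl)cyclopentane‑1,3‑dione | CC(=O)CCC1(C)C(=O)CCC1=O | intermediate
4 | (3aS,7aS)‑3a‑hydroxy‑7a‑methyloctahydro‑1H‑indene‑1,5‑dione (cis‑fused Hajos ketol) | C1C(=O)CC[C@](C)(C(=O)CC2)[C@@]12O | intermediate (not isolated)
5 | (7aS)‑7a‑methyl‑2,3,7,7a‑tetrahydro‑1H‑indene‑1,5(6H)‑dione | C[C@]12CCC(=O)C=C1CCC2=O | intermediate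
6 | (3aR,7aS)‑7a‑methyloctahydro‑1H‑indene‑1,5‑dione (3a‑H and 7a‑CH3 cis) | C1C(=O)CC[C@](C)(C(=O)CC2)[C@@H]12 | intermediate
7 | (3a'R,7a'S)‑7a'‑methyloctahydrospiro[1,3‑dioxolane‑2,5'‑inden]‑1'‑one | C1C2(OCCO2)CC[C@](C)(C(=O)CC3)[C@@H]13 | intermediate
8 | potassium (3a'R,7a'S)‑7a'‑methyl‑3',3a',4',6',7',7a'‑hexahydrospiro[1,3‑dioxolane‑2,5'‑inden]‑1'‑olate | C1C2(OCCO2)CC[C@](C)(C([O-])=CC3)[C@@H]13.[K+] | intermediate (not isolated)
9 | (3a'R,7a'S)‑2'‑hydroxy‑7a'‑methyloctahydrospiro[1,3‑dioxolane‑2,5'‑inden]‑1'‑one (both C2' epimers) | C1C2(OCCO2)CC[C@](C)(C(=O)C(O)C3)[C@@H]13 | intermediate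
10 | 2‑(trimethylsilyl)ethyl (7R,8S)‑8‑methyl‑7‑(2‑oxoethyl)‑1,4‑dioxaspiro[4.5]decane‑8‑carboxylate | C1C2(OCCO2)CC[C@](C)(C(=O)OCC[Si](C)(C)C)[C@@H]1CC=O | intermediate
11 | 3‑bromobutan‑2‑one (racemic) | CC(Br)C(C)=O | starting material
12 | (3‑oxobutan‑2‑yl)triphenylphosphonium bromide | CC(=O)C(C)[P+](c1ccccc1)(c1ccccc1)c1ccccc1.[Br-] | intermediate
13 | 3‑(triphenylphosphoranylidene)butan‑2‑one | CC(=O)C(C)=P(c1ccccc1)(c1ccccc1)c1ccccc1 | intermediate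
14 | 2‑(trimethylsilyl)ethyl (7R,8S)‑8‑methyl‑7‑[(2E)‑3‑methyl‑4‑oxopent‑2‑en‑1‑yl]‑1,4‑dioxaspiro[4.5]decane‑8‑carboxylate | C1C2(OCCO2)CC[C@](C)(C(=O)OCC[Si](C)(C)C)[C@@H]1C/C=C(\C)C(C)=O | intermediate
15 | 2‑(trimethylsilyl)ethyl (7R,8S)‑8‑methyl‑7‑(3‑methyl‑4‑oxopentyl)‑1,4‑dioxaspiro[4.5]decane‑8‑carboxylate (1:1 at the side‑chain methine) | C1C2(OCCO2)CC[C@](C)(C(=O)OCC[Si](C)(C)C)[C@@H]1CCC(C)C(C)=O | intermediate
16 | 2‑(trimethylsilyl)ethyl (1S,2R)‑1‑methyl‑2‑(3‑methyl‑4‑oxopentyl)‑4‑oxocyclohexane‑1‑carboxylate (side‑chain methine epimers) | C1C(=O)CC[C@](C)(C(=O)OCC[Si](C)(C)C)[C@@H]1CCC(C)C(C)=O | intermediate (not isolated)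
17 | 2‑(trimethylsilyl)ethyl (1S,6S,8aR)‑1,5,6‑trimethyl‑4‑oxo‑1,2,3,4,6,7,8,8a‑octahydronaphthalene‑1‑carboxylate | CC1=C2C(=O)CC[C@](C)(C(=O)OCC[Si](C)(C)C)[C@@H]2CC[C@@H]1C | intermediate
18 | but‑3‑yn‑1‑ol | C#CCCO | starting material
19 | 1‑[(but‑3‑yn‑1‑yloxy)methyl]‑4‑methoxybenzene | C#CCCOCc1ccc(OC)cc1 | intermediate
20 | {(1E)‑4‑[(4‑methoxybenzyl)oxy]‑2‑methylbut‑1‑en‑1‑yl}dimethylalumane | C[Al](C)/C=C(\C)CCOCc1ccc(OC)cc1 | intermediate (not isolated)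
21 | ethyl (2E)‑5‑[(4‑methoxybenzyl)oxy]‑3‑methylpent‑2‑enoate | CCOC(=O)/C=C(\C)CCOCc1ccc(OC)cc1 | intermediate
22 | (2E)‑5‑[(4‑methoxybenzyl)oxy]‑3‑methylpent‑2‑en‑1‑ol | OC/C=C(\C)CCOCc1ccc(OC)cc1 | intermediate
23 | tert‑butyl{[(2E)‑5‑[(4‑methoxybenzyl)oxy]‑3‑methylpent‑2‑en‑1‑yl]oxy}dimethylsilane | CC(C)(C)[Si](C)(C)OC/C=C(\C)CCOCc1ccc(OC)cc1 | intermediate
24 | (3E)‑5‑{[tert‑butyl(dimethyl)silyl]oxy}‑3‑methylpent‑3‑en‑1‑ol | CC(C)(C)[Si](C)(C)OC/C=C(\C)CCO | intermediate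
25 | {[(2E)‑5‑bromo‑3‑methylpent‑2‑en‑1‑yl]oxy}(tert‑butyl)dimethylsilane | CC(C)(C)[Si](C)(C)OC/C=C(\C)CCBr | intermediate
26 | bromo[(3E)‑5‑{[tert‑butyl(dimethyl)silyl]oxy}‑3‑methylpent‑3‑en‑1‑yl]magnesium | CC(C)(C)[Si](C)(C)OC/C=C(\C)CC[Mg]Br | intermediate (not isolated)
27 | bromomagnesium C1(O)=C10 enolate of the 1,4‑adduct (9R, side chain α) | CC(C)(C)[Si](C)(C)OC/C=C(\C)CC[C@@]1(C)C2=C(O[Mg]Br)CC[C@](C)(C(=O)OCC[Si](C)(C)C)[C@@H]2CC[C@@H]1C | intermediate (not isolated)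
28 | 2‑(trimethylsilyl)ethyl (1S,5R,6S,8aR)‑5‑[(3E)‑5‑{[tert‑butyl(dimethyl)silyl]oxy}‑3‑methylpent‑3‑en‑1‑yl]‑1,5,6‑trimethyl‑4‑{[(trifluoromethyl)sulfonyl]oxy}‑1,2,3,5,6,7,8,8a‑octahydronaphthalene‑1‑carboxylate | CC(C)(C)[Si](C)(C)OC/C=C(\C)CC[C@@]1(C)C2=C(OS(=O)(=O)C(F)(F)F)CC[C@](C)(C(=O)OCC[Si](C)(C)C)[C@@H]2CC[C@@H]1C | intermediate
29 | 2‑(trimethylsilyl)ethyl (1S,5R,6S,8aR)‑5‑[(3E)‑5‑{[tert‑butyl(dimethyl)silyl]oxy}‑3‑methylpent‑3‑en‑1‑yl]‑1,5,6‑trimethyl‑1,2,3,5,6,7,8,8a‑octahydronaphthalene‑1‑carboxylate | CC(C)(C)[Si](C)(C)OC/C=C(\C)CC[C@@]1(C)C2=CCC[C@](C)(C(=O)OCC[Si](C)(C)C)[C@@H]2CC[C@@H]1C | intermediate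
30 | (1S,5R,6S,8aR)‑5‑[(3E)‑5‑hydroxy‑3‑methylpent‑3‑en‑1‑yl]‑1,5,6‑trimethyl‑1,2,3,5,6,7,8,8a‑octahydronaphthalene‑1‑carboxylic acid | OC/C=C(\C)CC[C@@]1(C)C2=CCC[C@](C)(C(=O)O)[C@@H]2CC[C@@H]1C | intermediate
31 | (1S,5R,6S,8aR)‑5‑[(3E)‑5‑acetoxy‑3‑methylpent‑3‑en‑1‑yl]‑1,5,6‑trimethyl‑1,2,3,5,6,7,8,8a‑octahydronaphthalene‑1‑carboxylic acid | CC(=O)OC/C=C(\C)CC[C@@]1(C)C2=CCC[C@](C)(C(=O)O)[C@@H]2CC[C@@H]1C | target

**Step count**
Total step count: 21. Longest linear sequence: 13 steps (1–6, 9–11, 18–21).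

**Three steps most likely to fail, with fallbacks**

Step 6 (ketol cleavage in a non‑standard alcohol at a hindered carbonyl). The fallback sets out from 7, skips step 5, and comes back at 10. Ketone 7 is converted with Me3SiOTf/Et3N into its enol ether (3a'R,7a'S)‑7a'‑methyl‑1'‑(trimethylsilyloxy)‑3',3a',4',6',7',7a'‑hexahydrospiro[1,3‑dioxolane‑2,5'‑indene] F1. Ozonolysis (O3, CH2Cl2–MeOH, −78 °C; Me2S) cleaves the enol double bond to the aldehyde acid (7R,8S)‑8‑methyl‑7‑(2‑oxoethyl)‑1,4‑dioxaspiro[4.5]decane‑8‑carboxylic acid F2. The hindered acid is then O‑alkylated with 2‑(trimethylsilyl)ethyl 2,2,2‑trichloroacetimidate (toluene, 80 °C) to give 10.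

Step 11 (aldol cyclodehydration; possible stalling at a bridged aldol, deconjugation to the C8=C9 isomer, or a poor C8 ratio). The fallback sets out from 15 and comes back at 17, making the C9–C10 bond by Pd‑catalysed ketone α‑alkenylation instead of an aldol. Kinetic deprotonation of the methyl ketone (KN(SiMe3)2, −78 °C) and trapping with PhNTf2 gives 2‑(trimethylsilyl)ethyl (7R,8S)‑8‑methyl‑7‑{3‑methyl‑4‑[(trifluoromethylsulfonyl)oxy]pent‑4‑en‑1‑yl}‑1,4‑dioxaspiro[4.5]decane‑8‑carboxylate F3. Ketal hydrolysis (PPTS, wet acetone) gives 2‑(trimethylsilyl)ethyl (1S,2R)‑1‑methyl‑2‑{3‑methyl‑4‑[(trifluoromethylsulfonyl)oxy]pent‑4‑en‑1‑yl}‑4‑oxocyclohexane‑1‑carboxylate F4. Pd2(dba)3, 2‑dicyclohexylphosphino‑2',4',6'‑triisopropylbiphenyl and Cs2CO3 in toluene at 80 °C couple the C10 enolate with the alkenyl triflate (the C2 enolate cannot reach) to give 2‑(trimethylsilyl)ethyl (1S,8aR)‑1,6‑dimethyl‑5‑methylidene‑4‑oxodecahydronaphthalene‑1‑carboxylate F5. DBU in toluene at 80 °C then moves the exocyclic alkene into conjugation and equilibrates C8, giving 17.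

Step 18 (1,4‑addition to a hindered tetrasubstituted enone; γ‑deprotonation or 1,2‑addition may win). The fallback sets out from 17 and comes back at 29, building C9 by a sigmatropic shift.
- BH3·SMe2 with (R)‑2‑methyl‑CBS‑oxazaborolidine delivers hydride to the β face and gives the axial α‑alcohol 2‑(trimethylsilyl)ethyl (1S,4S,6S,8aR)‑4‑hydroxy‑1,5,6‑trimethyl‑1,2,3,4,6,7,8,8a‑octahydronaphthalene‑1‑carboxylate F6.
- Johnson–Claisen rearrangement (MeC(OEt)3, cat. EtCO2H, 140 °C) transfers the C1–O chirality suprafacially to C9, α and anti to the C8 methyl, and sets C1=C10, giving 2‑(trimethylsilyl)ethyl (1S,5R,6S,8aR)‑5‑(2‑ethoxy‑2‑oxoethyl)‑1,5,6‑trimethyl‑1,2,3,5,6,7,8,8a‑octahydronaphthalene‑1‑carboxylate F7.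
- LiBH4 reduces only the unhindered ethyl ester, giving 2‑(trimethylsilyl)ethyl (1S,5R,6S,8aR)‑5‑(2‑hydroxyethyl)‑1,5,6‑trimethyl‑1,2,3,5,6,7,8,8a‑octahydronaphthalene‑1‑carboxylate F8.
- I2/PPh3/imidazole gives 2‑(trimethylsilyl)ethyl (1S,5R,6S,8aR)‑5‑(2‑iodoethyl)‑1,5,6‑trimethyl‑1,2,3,5,6,7,8,8a‑octahydronaphthalene‑1‑carboxylate F9.
- t‑BuLi then B‑methoxy‑9‑BBN gives the lithium B‑alkyl‑B‑methoxy‑9‑borabicyclo[3.3.1]nonane ate complex F10.
- The coupling partner comes from but‑2‑yn‑1‑ol: silylation gives tert‑butyl(but‑2‑yn‑1‑yloxy)dimethylsilane F11, and Cp2Zr(H)Cl hydrozirconation followed by I2 gives tert‑butyl{[(2E)‑3‑iodobut‑2‑en‑1‑yl]oxy}dimethylsilane F12.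
- B‑alkyl Suzuki coupling of F10 with F12 (Pd(dppf)Cl2, K3PO4, DMF, 20 °C) gives 29.

Further compounds
F1 | step 6 | (3a'R,7a'S)‑7a'‑methyl‑1'‑(trimethylsilyloxy)‑3',3a',4',6',7',7a'‑hexahydrospiro[1,3‑dioxolane‑2,5'‑indene] | C1C2(OCCO2)CC[C@](C)(C(O[Si](C)(C)C)=CC3)[C@@H]13
F2 | step 6 | (7R,8S)‑8‑methyl‑7‑(2‑oxoethyl)‑1,4‑dioxaspiro[4.5]decane‑8‑carboxylic acid | C1C2(OCCO2)CC[C@](C)(C(=O)O)[C@@H]1CC=O
F3 | step 11 | 2‑(trimethylsilyl)ethyl (7R,8S)‑8‑methyl‑7‑{3‑methyl‑4‑[(trifluoromethylsulfonyl)oxy]pent‑4‑en‑1‑yl}‑1,4‑dioxaspiro[4.5]decane‑8‑carboxylate | C1C2(OCCO2)CC[C@](C)(C(=O)OCC[Si](C)(C)C)[C@@H]1CCC(C)C(=C)OS(=O)(=O)C(F)(F)F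
F4 | step 11 | 2‑(trimethylsilyl)ethyl (1S,2R)‑1‑methyl‑2‑{3‑methyl‑4‑[(trifluoromethylsulfonyl)oxy]pent‑4‑en‑1‑yl}‑4‑oxocyclohexane‑1‑carboxylate | C1C(=O)CC[C@](C)(C(=O)OCC[Si](C)(C)C)[C@@H]1CCC(C)C(=C)OS(=O)(=O)C(F)(F)F
F5 | step 11 | 2‑(trimethylsilyl)ethyl (1S,8aR)‑1,6‑dimethyl‑5‑methylidene‑4‑oxodecahydronaphthalene‑1‑carboxylate (mixture at C4a and C6) | C=C1C2C(=O)CC[C@](C)(C(=O)OCC[Si](C)(C)C)[C@@H]2CCC1C
F6 | step 18 | 2‑(trimethylsilyl)ethyl (1S,4S,6S,8aR)‑4‑hydroxy‑1,5,6‑trimethyl‑1,2,3,4,6,7,8,8a‑octahydronaphthalene‑1‑carboxylate | CC1=C2[C@@H](O)CC[C@](C)(C(=O)OCC[Si](C)(C)C)[C@@H]2CC[C@@H]1C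
F7 | step 18 | 2‑(trimethylsilyl)ethyl (1S,5R,6S,8aR)‑5‑(2‑ethoxy‑2‑oxoethyl)‑1,5,6‑trimethyl‑1,2,3,5,6,7,8,8a‑octahydronaphthalene‑1‑carboxylate | CCOC(=O)C[C@@]1(C)C2=CCC[C@](C)(C(=O)OCC[Si](C)(C)C)[C@@H]2CC[C@@H]1C
F8 | step 18 | 2‑(trimethylsilyl)ethyl (1S,5R,6S,8aR)‑5‑(2‑hydroxyethyl)‑1,5,6‑trimethyl‑1,2,3,5,6,7,8,8a‑octahydronaphthalene‑1‑carboxylate | OCC[C@@]1(C)C2=CCC[C@](C)(C(=O)OCC[Si](C)(C)C)[C@@H]2CC[C@@H]1C
F9 | step 18 | 2‑(trimethylsilyl)ethyl (1S,5R,6S,8aR)‑5‑(2‑iodoethyl)‑1,5,6‑trimethyl‑1,2,3,5,6,7,8,8a‑octahydronaphthalene‑1‑carboxylate | ICC[C@@]1(C)C2=CCC[C@](C)(C(=O)OCC[Si](C)(C)C)[C@@H]2CC[C@@H]1C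
F10 | step 18 | lithium B‑methoxy‑B‑alkyl‑9‑borabicyclo[3.3.1]nonane ate complex of F9 (boron on C12) | [Li+].CO[B-]1(CC[C@@]2(C)C3=CCC[C@](C)(C(=O)OCC[Si](C)(C)C)[C@@H]3CC[C@@H]2C)C4CCCC1CCC4
F11 | step 18 | tert‑butyl(but‑2‑yn‑1‑yloxy)dimethylsilane | CC#CCO[Si](C)(C)C(C)(C)C
F12 | step 18 | tert‑butyl{[(2E)‑3‑iodobut‑2‑en‑1‑yl]oxy}dimethylsilane | I/C(C)=C/CO[Si](C)(C)C(C)(C)C
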